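Time is what you have to stretch here: the readings stop at 15.0 h, and the question stands at 20 h.

| setting | west | north-east | dawn | autumn | summer | midnight | winter |
|---|---|---|---|---|---|---|---|
| G | 0.083 M | 0.21 M | 0.15 M | 0.30 M | 0.12 M | 0.22 M | 0.080 M |
| remark | run made earlier | run made earlier |  |  |  |  |  |
| time |  |  | 20 h | 20 h | 20 h | 20 h | 20 h |

| run | time / h | Q / % | G / % |
|---|---|---|---|
| west | 1.33 | 1 | 73 |
| west | 4.00 | 6 | 32 |
| west | 6.00 | 11 | 23 |
| west | 10.0 | 35 | 7 |
| west | 15.0 | 61 | 3 |
| north-east | 1.33 | 2 | 71 |
| north-east | 4.00 | 3 | 35 |
| north-east | 6.00 | 15 | 18 |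
| north-east | 10.0 | 43 | 8 |
| north-east | 15.0 | 70 | 4 |

(scatter of a reading: 1.5 percentage points)

1. ranking by amount of Q, in percent of the G charged, from high to low, at 20 h (dawn / autumn / summer / midnight / winter)
2. the amount of Q, in percent of the G charged of the flask you put first, at 20 h
3. the amount of Q, in percent of the G charged of the flask you put last, at 20 h

- a reading or a percentage of Q counts all its forms, free or not

Start from the gap between the runs. At 15.0 h the north-east run shows 70% of Q and the west run 61%. Suppose each flask withholds the same concentration from Q, whatever [G] was charged. The percentage withheld then goes as the reciprocal of the charge, so the gap divided by the difference of the reciprocal charges gives 12.4 mM. Call this the toll: a mass-balance deficit counted as a concentration, not as a percentage. The gap at 10.0 h gives 11.0 mM, which is close, given 1.5 percentage points on each reading.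

Now take the toll off the west run. The rest, neither Q nor toll, is 50.1% at 10.0 h and 24.1% at 15.0 h. The same ratio over the next equal step of time leaves 11.6% at 20 h. Now suppose the rest is the same percentage of the charge in each flask, as the G readings at 15.0 h, 3% in the west run and 4% in the north-east run, allow. Your first answer is then 73.0% for winter and 84.3% for autumn.

The weak link is the constant toll, which read lower at 10.0 h than at 15.0 h. So go round once more: put the first answer back in and let the toll grow in step with the fall of the rest, which gives 13.0 mM. Commit to 72.1% for winter and 84.1% for autumn, with the flasks ranked by charge.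

The forecast gives autumn > midnight > dawn > summer > winter, with 88% first and 78% last, on the ground that “higher charge gives more Q”. It shares your order but stands higher than your reckoning at both ends.

The flasks give autumn > midnight > dawn > summer > winter, with 85.9% for autumn and 71.9% for winter.

    G → E (k = 7.11 × 10⁻⁵ /s)
    J ⇌ Q, rate k2*(cs2 - [Q]) while solid is left; crystals form when [Q] > cs2 (solubility = 16.0 mM, k = 0.00379 /s)
    Q ⇌ Z (K = 1.00, k = 6.04 × 10⁻⁵ /s)
    X → D (k = 1.63 × 10⁻⁴ /s)
    E → X (k = 7.38 × 10⁻⁵ /s)
    D → Q (k = 1.44 × 10⁻⁴ /s)

The same division on this result turns the gap of 14 points between autumn and winter into 15.2 mM, and winter holds 15.5 mM as Z at 20.0 h. The neighbouring flask is autumn stopped at 8.0 h. There the toll of 12.4 mM, divided by the [G] charged to autumn, reckons 4.12% of the charge withheld. That flask holds 29.5% of Q and 3.79% of Z.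

The runs stem from a simulated flask from invented constants; noise was put on by code.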